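## Retrosynthetic overview

1. The C11=C12 and C11'=C12' double bonds are made last, by two E-selective Horner–Wadsworth–Emmons olefinations of (2E,4E,6E)-2,7-dimethylocta-2,4,6-trienedial: first with the ring A C15 enyne phosphonate, then with the ring B C15 enyne phosphonate. One desilylation ends the route.
2. Ring A C15 unit: Sonogashira coupling at C6–C7 of a ring A alkenyl nonaflate with a C5 enyne phosphonate. The C6–O sulfonate and the C3 acetate (Baeyer–Villiger, retention) both come from one cyclohexenyl silyl enol ether.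
3. Ring A is the only ring that is built, and it is built first. Its tetrasubstituted C5=C6 double bond lies between C4H2 and the quaternary C1, with the oxygen-bearing C3 para to the alkyne-bearing C6. With C6 at the enol (ketone) oxidation level, C4=C5–C6(OSi)=C1 is a 2-silyloxydiene, and ring A is its Diels–Alder adduct with a two-carbon enone (C2–C3); this closes C3–C4 and C1–C2 together and sets C3.
4. Ring B is not constructed; it is carried in from 2,6,6-trimethylcyclohex-2-ene-1,4-dione. Asymmetric transfer hydrogenation sets C3', acetylide addition and oxidative 1,3-transposition put the alkyne on C6' and oxygen on C4', and a face-selective hydride reduction gives the cis-diol.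

Key step: step 3

Remark: carotenoid locants are used (C1–C6 = 3-hydroxy ring A, primed locants = diol ring B); TBS = tert-butyldimethylsilyl, Nf = nonafluorobutane-1-sulfonyl; compounds 1, 2, 5, 9, 14 and 16 are taken as catalogue chemicals.

## Route

Step 1
Reactants: 1 N-methoxy-N,2-dimethylpropanamide; 2 prop-1-en-2-ylmagnesium bromide
Product: 3 2,4-dimethylpent-1-en-3-one
Conditions: THF, 0 °C; then cold 1 M HCl
Reagents that add atoms: none
Why: Weinreb ketone synthesis; the chelated tetrahedral adduct prevents over-addition, and the acidic quench keeps the released amine from adding to the enone.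

Step 2
Reactants: 3 2,4-dimethylpent-1-en-3-one
Product: 4 tert-butyl[(2,4-dimethylpenta-1,3-dien-3-yl)oxy]dimethylsilane
Conditions: TBSOTf, Et3N, CH2Cl2, 0 °C to rt
Reagents that add atoms: tert-butyldimethylsilyl trifluoromethanesulfonate, CC(C)(C)[Si](C)(C)OS(=O)(=O)C(F)(F)F
Why: Soft enolisation (silyl triflate/amine) at the only enolisable position, the isopropyl methine, should give the cross-conjugated 2-silyloxydiene without a free enolate that could add to the enone.

Step 3
Reactants: 4 tert-butyl[(2,4-dimethylpenta-1,3-dien-3-yl)oxy]dimethylsilane; 5 but-3-en-2-one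
Product: 6 1-[(1R)-4-(TBS-oxy)-3,5,5-trimethylcyclohex-3-en-1-yl]ethan-1-one
Conditions: (R)-3,3-diphenyl-1-(2-methylphenyl)tetrahydro-1H,3H-pyrrolo[1,2-c][1,3,2]oxazaborole (20 mol %), HNTf2 (18 mol %), CH2Cl2, −78 to −40 °C
Reagents that add atoms: none
Why: Catalytic enantioselective Diels–Alder reaction of a 2-silyloxydiene with an enone under a protonated chiral oxazaborolidine (closest known type: cationic oxazaborolidine-catalysed [4+2] additions of 2-silyloxybutadienes to acrylates and enones); the boron-bound s-trans enone is attacked at its unsubstituted β-carbon (C2) by the fully substituted enol-ether terminus C1, and C3–C4 closes onto the diene CH2 terminus in the same, strongly asynchronous event. Ring A is closed in the [4+2] mode; should the addition become stepwise, a 6-endo-trig Mukaiyama–Michael closure of the boron enolate onto the silyloxocarbenium-activated enone leads to the same product. The single new stereocentre C3 is set by the catalyst: the α-C–H···O contact holds the enone on the convex face of the bicycle with its C=C stacked on the cis phenyl group, so C4 should add to the exposed Re face of C-α and give the (R)-centre that becomes (3R) after the stereoretentive oxidation of step 5. The regiochemistry (acetyl on C3, para to C6–O) is secured by the silyloxy group, which makes C1 the nucleophilic terminus and outweighs the methyl groups; there is no endo/exo question because only one stereocentre forms. The quaternary C1 is made at an unhindered CH2 acceptor, which is why the gem-dimethyl terminus, a poor partner in thermal cycloadditions, is tolerated. Low temperature and the non-nucleophilic triflimide counter-ion are needed to keep proto-desilylation of 4 slower than the cycloaddition.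

Step 4
Reactants: 6 1-[(1R)-4-(TBS-oxy)-3,5,5-trimethylcyclohex-3-en-1-yl]ethan-1-one
Product: 7 (4R)-4-acetyl-2,6,6-trimethylcyclohex-1-en-1-yl nonafluorobutane-1-sulfonate
Conditions: n-C4F9SO2F (1.3 equiv), Bu4N[Ph3SiF2] (10 mol %), THF, −30 to 0 °C
Reagents that add atoms: nonafluorobutane-1-sulfonyl fluoride, FS(=O)(=O)C(F)(F)C(F)(F)C(F)(F)C(F)(F)F
Why: Fluoride-catalysed conversion of a silyl enol ether into an alkenyl nonaflate; the C5=C6 enolate is released regiospecifically in catalytic concentration and should be sulfonylated faster than it exchanges protons with the acetyl group, fluoride being regenerated from the sulfonyl fluoride.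

Step 5
Reactants: 7 (4R)-4-acetyl-2,6,6-trimethylcyclohex-1-en-1-yl nonafluorobutane-1-sulfonate
Product: 8 (4R)-4-acetoxy-2,6,6-trimethylcyclohex-1-en-1-yl nonafluorobutane-1-sulfonate
Conditions: mCPBA, NaHCO3, CH2Cl2, rt to 40 °C
Reagents that add atoms: 3-chloroperoxybenzoic acid, OOC(=O)c1cccc(Cl)c1
Why: Baeyer–Villiger oxidation; the secondary ring carbon migrates in preference to methyl with retention, so the (R)-acetyl centre becomes the (R)-acetate, and the electron-poor tetrasubstituted alkenyl sulfonate should not be epoxidised.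

Step 6
Reactants: 9 (2E)-3-methylpent-2-en-4-yn-1-ol
Product: 10 (2E)-1-bromo-3-methylpent-2-en-4-yne
Conditions: PBr3, pyridine (cat.), Et2O, −10 °C
Reagents that add atoms: phosphorus tribromide, BrP(Br)Br
Why: SN2 bromination of a primary allylic alcohol at low temperature, which leaves the (E)-double bond and the terminal alkyne untouched.

Step 7
Reactants: 10 (2E)-1-bromo-3-methylpent-2-en-4-yne
Product: 11 diethyl [(2E)-3-methylpent-2-en-4-yn-1-yl]phosphonate
Conditions: P(OEt)3, 90 °C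
Reagents that add atoms: triethyl phosphite, CCOP(OCC)OCC
Why: Michaelis–Arbuzov reaction of a primary allylic bromide; SN2 attack by phosphorus retains the (E)-geometry.

Step 8
Reactants: 8 (4R)-4-acetoxy-2,6,6-trimethylcyclohex-1-en-1-yl nonafluorobutane-1-sulfonate; 11 diethyl [(2E)-3-methylpent-2-en-4-yn-1-yl]phosphonate
Product: 12 (1R)-4-[(3E)-5-(diethoxyphosphoryl)-3-methylpent-3-en-1-yn-1-yl]-3,5,5-trimethylcyclohex-3-en-1-yl acetate
Conditions: Pd(PPh3)4 (5 mol %), CuI (10 mol %), i-Pr2NH, DMF, 50 °C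
Reagents that add atoms: none
Why: Sonogashira coupling of an alkenyl nonaflate with a terminal alkyne forms C6–C7 and gives the conjugated C5=C6–C7≡C8 enyne; acetate and phosphonate are inert.

Step 9
Reactants: 12 (1R)-4-[(3E)-5-(diethoxyphosphoryl)-3-methylpent-3-en-1-yn-1-yl]-3,5,5-trimethylcyclohex-3-en-1-yl acetate
Product: 13 diethyl [(2E)-5-[(4R)-4-hydroxy-2,6,6-trimethylcyclohex-1-en-1-yl]-3-methylpent-2-en-4-yn-1-yl]phosphonate
Conditions: K2CO3, EtOH, rt
Reagents that add atoms: none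
Why: Transesterification of the secondary acetate; ethanol makes any exchange at the diethyl phosphonate degenerate, and C3 is not involved.

Step 10
Reactants: 13 diethyl [(2E)-5-[(4R)-4-hydroxy-2,6,6-trimethylcyclohex-1-en-1-yl]-3-methylpent-2-en-4-yn-1-yl]phosphonate; 14 (2E,4E,6E)-2,7-dimethylocta-2,4,6-trienedial (3 equiv)
Product: 15 (2E,4E,6E,8E,10E)-13-[(4R)-4-hydroxy-2,6,6-trimethylcyclohex-1-en-1-yl]-2,7,11-trimethyltrideca-2,4,6,8,10-pentaen-12-ynal
Conditions: KOt-Bu (2.2 equiv) added to the mixture of 13 and 14, THF, −40 to 0 °C, dark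
Reagents that add atoms: none
Why: Horner–Wadsworth–Emmons olefination of an allylic phosphonate should form C11=C12 with E-geometry; the excess of the symmetrical dialdehyde holds the reaction at mono-olefination, and the hydroxyl is carried as its alkoxide.

Step 11
Reactants: 16 2,6,6-trimethylcyclohex-2-ene-1,4-dione
Product: 17 (4S)-4-hydroxy-2,6,6-trimethylcyclohex-2-en-1-one
Conditions: RuCl[(S,S)-TsNCH(Ph)CH(Ph)NH2](p-cymene) (0.5 mol %), i-PrOH, rt
Reagents that add atoms: none
Why: Noyori asymmetric transfer hydrogenation; only the unhindered C4 carbonyl reacts, and with the ring C=C acting as the π-substituent the (S,S)-catalyst should give the (4S)-alcohol, which becomes C3' of ring B.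

Step 12
Reactants: 17 (4S)-4-hydroxy-2,6,6-trimethylcyclohex-2-en-1-one
Product: 18 (4S)-4-(TBS-oxy)-2,6,6-trimethylcyclohex-2-en-1-one
Conditions: TBSCl, imidazole, DMF, rt
Reagents that add atoms: tert-butyldimethylsilyl chloride, CC(C)(C)[Si](C)(C)Cl
Why: Standard silylation of a secondary alcohol; the stereocentre is not touched.

Step 13
Reactants: 9 (2E)-3-methylpent-2-en-4-yn-1-ol
Product: 19 tert-butyldimethyl{[(2E)-3-methylpent-2-en-4-yn-1-yl]oxy}silane
Conditions: TBSCl, imidazole, CH2Cl2, 0 °C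
Reagents that add atoms: tert-butyldimethylsilyl chloride, CC(C)(C)[Si](C)(C)Cl
Why: Silylation of the primary alcohol so that the alkyne can be metallated.

Step 14
Reactants: 19 tert-butyldimethyl{[(2E)-3-methylpent-2-en-4-yn-1-yl]oxy}silane; 18 (4S)-4-(TBS-oxy)-2,6,6-trimethylcyclohex-2-en-1-one
Product: 21 (4S)-4-(TBS-oxy)-1-[(3E)-5-(TBS-oxy)-3-methylpent-3-en-1-yn-1-yl]-2,6,6-trimethylcyclohex-2-en-1-ol (both C1 epimers), via lithium acetylide 20 (not isolated)
Conditions: n-BuLi, THF, −78 °C; then 18, −78 to −20 °C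
Reagents that add atoms: none
Why: 1,2-Addition of a small lithium acetylide to the hindered enone carbonyl; the new carbinol centre is formed as a mixture and is removed in step 15.

Step 15
Reactants: 21 (4S)-4-(TBS-oxy)-1-[(3E)-5-(TBS-oxy)-3-methylpent-3-en-1-yn-1-yl]-2,6,6-trimethylcyclohex-2-en-1-ol
Product: 22 (6S)-6-(TBS-oxy)-3-[(3E)-5-(TBS-oxy)-3-methylpent-3-en-1-yn-1-yl]-2,4,4-trimethylcyclohex-2-en-1-one
Conditions: pyridinium chlorochromate (C5H5NH[CrO3Cl]), 4 Å molecular sieves, CH2Cl2, rt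
Reagents that add atoms: pyridinium chlorochromate, [O-][Cr](=O)(=O)Cl.c1cc[nH+]cc1
Why: Babler–Dauben oxidative 1,3-transposition; [3,3]-shift of the tertiary allylic chromate ester and oxidation give the enone with C5'=C6' conjugated to the alkyne and the carbonyl at C4', while the silyloxy centre keeps its configuration.

Step 16
Reactants: 22 (6S)-6-(TBS-oxy)-3-[(3E)-5-(TBS-oxy)-3-methylpent-3-en-1-yn-1-yl]-2,4,4-trimethylcyclohex-2-en-1-one
Product: 23 (1R,6S)-6-(TBS-oxy)-3-[(3E)-5-(TBS-oxy)-3-methylpent-3-en-1-yn-1-yl]-2,4,4-trimethylcyclohex-2-en-1-ol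
Conditions: LiBH(s-Bu)3, THF, −78 °C
Reagents that add atoms: none
Why: 1,2-Reduction by a bulky hydride, which should attack anti to the adjacent C–OSi bond (equatorial approach) and so place the new C4' hydroxyl cis to the C3' silyloxy group; conjugate reduction is disfavoured at the fully substituted β-carbon.

Step 17
Reactants: 23 (1R,6S)-6-(TBS-oxy)-3-[(3E)-5-(TBS-oxy)-3-methylpent-3-en-1-yn-1-yl]-2,4,4-trimethylcyclohex-2-en-1-ol
Product: 24 tert-butyl{[(2E)-5-[(3R,4S)-3,4-bis(TBS-oxy)-2,6,6-trimethylcyclohex-1-en-1-yl]-3-methylpent-2-en-4-yn-1-yl]oxy}dimethylsilane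
Conditions: TBSOTf, 2,6-lutidine, CH2Cl2, −78 to 0 °C
Reagents that add atoms: tert-butyldimethylsilyl trifluoromethanesulfonate, CC(C)(C)[Si](C)(C)OS(=O)(=O)C(F)(F)F
Why: Silyl triflate silylation of the hindered, acid-sensitive allylic alcohol under basic conditions.

Step 18
Reactants: 24 tert-butyl{[(2E)-5-[(3R,4S)-3,4-bis(TBS-oxy)-2,6,6-trimethylcyclohex-1-en-1-yl]-3-methylpent-2-en-4-yn-1-yl]oxy}dimethylsilane
Product: 25 (2E)-5-[(3R,4S)-3,4-bis(TBS-oxy)-2,6,6-trimethylcyclohex-1-en-1-yl]-3-methylpent-2-en-4-yn-1-ol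
Conditions: HF·pyridine, pyridine, THF, 0 °C
Reagents that add atoms: none
Why: Sterically controlled selective cleavage of the primary silyl ether in the presence of two hindered secondary ones.

Step 19
Reactants: 25 (2E)-5-[(3R,4S)-3,4-bis(TBS-oxy)-2,6,6-trimethylcyclohex-1-en-1-yl]-3-methylpent-2-en-4-yn-1-ol
Product: 26 (3R,4S)-1-[(3E)-5-bromo-3-methylpent-3-en-1-yn-1-yl]-3,4-bis(TBS-oxy)-2,6,6-trimethylcyclohex-1-ene
Conditions: CBr4, PPh3, 2,6-lutidine, CH2Cl2, −20 °C
Reagents that add atoms: carbon tetrabromide, BrC(Br)(Br)Br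
Why: Appel bromination of the primary allylic alcohol under neutral conditions that spare the allylic silyl ether and the (E)-geometry.

Step 20
Reactants: 26 (3R,4S)-1-[(3E)-5-bromo-3-methylpent-3-en-1-yn-1-yl]-3,4-bis(TBS-oxy)-2,6,6-trimethylcyclohex-1-ene
Product: 27 diethyl [(2E)-5-[(3R,4S)-3,4-bis(TBS-oxy)-2,6,6-trimethylcyclohex-1-en-1-yl]-3-methylpent-2-en-4-yn-1-yl]phosphonate
Conditions: P(OEt)3, 90 °C
Reagents that add atoms: triethyl phosphite, CCOP(OCC)OCC
Why: Michaelis–Arbuzov reaction of the primary allylic bromide with retention of the (E)-geometry.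

Step 21
Reactants: 27 diethyl [(2E)-5-[(3R,4S)-3,4-bis(TBS-oxy)-2,6,6-trimethylcyclohex-1-en-1-yl]-3-methylpent-2-en-4-yn-1-yl]phosphonate; 15 (2E,4E,6E,8E,10E)-13-[(4R)-4-hydroxy-2,6,6-trimethylcyclohex-1-en-1-yl]-2,7,11-trimethyltrideca-2,4,6,8,10-pentaen-12-ynal
Product: 28 (3R,3'S,4'R)-3',4'-bis-O-TBS-7,8,7',8'-tetradehydro-β,β-carotene-3,3',4'-triol
Conditions: KOt-Bu (2.5 equiv) added to the mixture of 27 and 15, THF, −40 to 0 °C, dark
Reagents that add atoms: none
Why: Second Horner–Wadsworth–Emmons olefination should form C11'=C12' with E-geometry and complete the C40 chain; low temperature and exclusion of light and iodine protect the 9E and 9'E bonds, and no stereocentre is touched.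

Step 22
Reactants: 28 (3R,3'S,4'R)-3',4'-bis-O-TBS-7,8,7',8'-tetradehydro-β,β-carotene-3,3',4'-triol
Product: 29 (3R,3'S,4'R)-7,8,7',8'-tetradehydro-β,β-carotene-3,3',4'-triol (CNP0323983.1)
Conditions: Bu4NF, THF, 0 °C to rt, dark, argon
Reagents that add atoms: none
Why: Fluoride-mediated desilylation under non-acidic conditions, which spares the acid-sensitive allylic C4' hydroxyl and the polyene.

## Compound list

1 | N-methoxy-N,2-dimethylpropanamide | CC(C)C(=O)N(C)OC | starting material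
2 | prop-1-en-2-ylmagnesium bromide | CC(=C)[Mg]Br | starting material
3 | 2,4-dimethylpent-1-en-3-one | CC(C)C(=O)C(C)=C | intermediate
4 | tert-butyl[(2,4-dimethylpenta-1,3-dien-3-yl)oxy]dimethylsilane | CC(C)=C(O[Si](C)(C)C(C)(C)C)C(C)=C | intermediate
5 | but-3-en-2-one | CC(=O)C=C | starting material
6 | 1-[(1R)-4-(TBS-oxy)-3,5,5-trimethylcyclohex-3-en-1-yl]ethan-1-one | CC1=C(O[Si](C)(C)C(C)(C)C)C(C)(C)C[C@H](C(C)=O)C1 | intermediate
7 | (4R)-4-acetyl-2,6,6-trimethylcyclohex-1-en-1-yl nonafluorobutane-1-sulfonate | CC1=C(OS(=O)(=O)C(F)(F)C(F)(F)C(F)(F)C(F)(F)F)C(C)(C)C[C@H](C(C)=O)C1 | intermediate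
8 | (4R)-4-acetoxy-2,6,6-trimethylcyclohex-1-en-1-yl nonafluorobutane-1-sulfonate | CC1=C(OS(=O)(=O)C(F)(F)C(F)(F)C(F)(F)C(F)(F)F)C(C)(C)C[C@H](OC(C)=O)C1 | intermediate
9 | (2E)-3-methylpent-2-en-4-yn-1-ol | C#C/C(C)=C/CO | starting material
10 | (2E)-1-bromo-3-methylpent-2-en-4-yne | C#C/C(C)=C/CBr | intermediate
11 | diethyl [(2E)-3-methylpent-2-en-4-yn-1-yl]phosphonate | C#C/C(C)=C/CP(=O)(OCC)OCC | intermediate
12 | (1R)-4-[(3E)-5-(diethoxyphosphoryl)-3-methylpent-3-en-1-yn-1-yl]-3,5,5-trimethylcyclohex-3-en-1-yl acetate | CC1=C(C#C/C(C)=C/CP(=O)(OCC)OCC)C(C)(C)C[C@H](OC(C)=O)C1 | intermediate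
13 | diethyl [(2E)-5-[(4R)-4-hydroxy-2,6,6-trimethylcyclohex-1-en-1-yl]-3-methylpent-2-en-4-yn-1-yl]phosphonate | CC1=C(C#C/C(C)=C/CP(=O)(OCC)OCC)C(C)(C)C[C@H](O)C1 | intermediate
14 | (2E,4E,6E)-2,7-dimethylocta-2,4,6-trienedial | O=C/C(C)=C/C=C/C=C(C)/C=O | starting material
15 | (2E,4E,6E,8E,10E)-13-[(4R)-4-hydroxy-2,6,6-trimethylcyclohex-1-en-1-yl]-2,7,11-trimethyltrideca-2,4,6,8,10-pentaen-12-ynal | CC1=C(C#C/C(C)=C/C=C/C(C)=C/C=C/C=C(C)/C=O)C(C)(C)C[C@H](O)C1 | intermediate
16 | 2,6,6-trimethylcyclohex-2-ene-1,4-dione | CC1=CC(=O)CC(C)(C)C1=O | starting material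
17 | (4S)-4-hydroxy-2,6,6-trimethylcyclohex-2-en-1-one | CC1=C[C@@H](O)CC(C)(C)C1=O | intermediate
18 | (4S)-4-(TBS-oxy)-2,6,6-trimethylcyclohex-2-en-1-one | CC1=C[C@@H](O[Si](C)(C)C(C)(C)C)CC(C)(C)C1=O | intermediate
19 | tert-butyldimethyl{[(2E)-3-methylpent-2-en-4-yn-1-yl]oxy}silane | C#C/C(C)=C/CO[Si](C)(C)C(C)(C)C | intermediate
20 | lithium acetylide of 19, {(3E)-5-(TBS-oxy)-3-methylpent-3-en-1-yn-1-yl}lithium | [Li]C#C/C(C)=C/CO[Si](C)(C)C(C)(C)C | intermediate
21 | (4S)-4-(TBS-oxy)-1-[(3E)-5-(TBS-oxy)-3-methylpent-3-en-1-yn-1-yl]-2,6,6-trimethylcyclohex-2-en-1-ol (both C1 epimers) | CC1=C[C@@H](O[Si](C)(C)C(C)(C)C)CC(C)(C)C1(O)C#C/C(C)=C/CO[Si](C)(C)C(C)(C)C | intermediate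
22 | (6S)-6-(TBS-oxy)-3-[(3E)-5-(TBS-oxy)-3-methylpent-3-en-1-yn-1-yl]-2,4,4-trimethylcyclohex-2-en-1-one | CC1=C(C#C/C(C)=C/CO[Si](C)(C)C(C)(C)C)C(C)(C)C[C@H](O[Si](C)(C)C(C)(C)C)C1=O | intermediate
23 | (1R,6S)-6-(TBS-oxy)-3-[(3E)-5-(TBS-oxy)-3-methylpent-3-en-1-yn-1-yl]-2,4,4-trimethylcyclohex-2-en-1-ol | CC1=C(C#C/C(C)=C/CO[Si](C)(C)C(C)(C)C)C(C)(C)C[C@H](O[Si](C)(C)C(C)(C)C)[C@@H]1O | intermediate
24 | tert-butyl{[(2E)-5-[(3R,4S)-3,4-bis(TBS-oxy)-2,6,6-trimethylcyclohex-1-en-1-yl]-3-methylpent-2-en-4-yn-1-yl]oxy}dimethylsilane | CC1=C(C#C/C(C)=C/CO[Si](C)(C)C(C)(C)C)C(C)(C)C[C@H](O[Si](C)(C)C(C)(C)C)[C@@H]1O[Si](C)(C)C(C)(C)C | intermediate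
25 | (2E)-5-[(3R,4S)-3,4-bis(TBS-oxy)-2,6,6-trimethylcyclohex-1-en-1-yl]-3-methylpent-2-en-4-yn-1-ol | CC1=C(C#C/C(C)=C/CO)C(C)(C)C[C@H](O[Si](C)(C)C(C)(C)C)[C@@H]1O[Si](C)(C)C(C)(C)C | intermediate
26 | (3R,4S)-1-[(3E)-5-bromo-3-methylpent-3-en-1-yn-1-yl]-3,4-bis(TBS-oxy)-2,6,6-trimethylcyclohex-1-ene | CC1=C(C#C/C(C)=C/CBr)C(C)(C)C[C@H](O[Si](C)(C)C(C)(C)C)[C@@H]1O[Si](C)(C)C(C)(C)C | intermediate
27 | diethyl [(2E)-5-[(3R,4S)-3,4-bis(TBS-oxy)-2,6,6-trimethylcyclohex-1-en-1-yl]-3-methylpent-2-en-4-yn-1-yl]phosphonate | CC1=C(C#C/C(C)=C/CP(=O)(OCC)OCC)C(C)(C)C[C@H](O[Si](C)(C)C(C)(C)C)[C@@H]1O[Si](C)(C)C(C)(C)C | intermediate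
28 | (3R,3'S,4'R)-3',4'-bis-O-TBS-7,8,7',8'-tetradehydro-β,β-carotene-3,3',4'-triol | CC1=C(C#C/C(C)=C/C=C/C(C)=C/C=C/C=C(C)/C=C/C=C(\C)C#CC2=C(C)[C@@H](O[Si](C)(C)C(C)(C)C)[C@@H](O[Si](C)(C)C(C)(C)C)CC2(C)C)C(C)(C)C[C@H](O)C1 | intermediate
29 | (3R,3'S,4'R)-7,8,7',8'-tetradehydro-β,β-carotene-3,3',4'-triol (CNP0323983.1) | CC1=C(C#C/C(C)=C/C=C/C(C)=C/C=C/C=C(C)/C=C/C=C(\C)C#CC2=C(C)[C@@H](O)[C@@H](O)CC2(C)C)C(C)(C)C[C@H](O)C1 | target

## Step count and risks

Total step count: 22. Longest linear sequence: 11 steps (16 → 29 through steps 11, 12 and 14–22); the ring A branch from 1 is 10 steps.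

Steps most likely to fail:

Step 3. The crowded diene may react stepwise, which would erode the enantiofacial discrimination, and the sense of induction rests on a transition-state model rather than on a result; the diene may also be lost by proto-desilylation under the acidic catalyst. The first remedy for a reversed sense is the mirror-image catalyst. The fallback with a different approach is an auxiliary-controlled cycloaddition: it sets out from 4, which is combined with commercial (4R)-3-acryloyl-4-benzyl-1,3-oxazolidin-2-one and Me2AlCl in CH2Cl2 at −78 °C. In the bidentate aluminium chelate the benzyl group covers one face, and the diene should add to the Re face of C-α to give (4R)-4-benzyl-3-{[(1R)-4-(TBS-oxy)-3,5,5-trimethylcyclohex-3-en-1-yl]carbonyl}-1,3-oxazolidin-2-one F1. Transamidation with MeONHMe·HCl/AlMe3 gives (1R)-4-(TBS-oxy)-N-methoxy-N,3,5,5-tetramethylcyclohex-3-ene-1-carboxamide F2, and MeMgBr then returns to the route at 6.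

Step 4. Proton transfer from C3–H or the acetyl methyl to the fluoride-generated enolate could precede sulfonylation, eroding the C3 configuration or sulfonylating the wrong enolate. The fallback removes the acidic ketone before the enolate is made. It sets out from 6: mild hydrolysis (AcOH, THF, H2O) gives (4R)-4-acetyl-2,2,6-trimethylcyclohexan-1-one F3; 1,2-bis(trimethylsilyloxy)ethane with catalytic TMSOTf at −78 °C ketalises only the unhindered acetyl group to give (4R)-2,2,6-trimethyl-4-(2-methyl-1,3-dioxolan-2-yl)cyclohexan-1-one F4; KN(SiMe3)2 followed by n-C4F9SO2F gives (4R)-2,6,6-trimethyl-4-(2-methyl-1,3-dioxolan-2-yl)cyclohex-1-en-1-yl nonafluorobutane-1-sulfonate F5; PPTS in wet acetone returns to the route at 7.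

Step 16. Hydride may be delivered to the wrong face of the C4' carbonyl, giving the trans-diol derivative, or may add in conjugate fashion along the enynone. The fallback makes the trans alcohol on purpose and inverts it. It sets out from 22: NaBH4/CeCl3 in MeOH (small hydride, axial attack) should give (1S,6S)-6-(TBS-oxy)-3-[(3E)-5-(TBS-oxy)-3-methylpent-3-en-1-yn-1-yl]-2,4,4-trimethylcyclohex-2-en-1-ol F6; Mitsunobu inversion with 4-nitrobenzoic acid, DIAD and PPh3 gives (1R,6S)-6-(TBS-oxy)-3-[(3E)-5-(TBS-oxy)-3-methylpent-3-en-1-yn-1-yl]-2,4,4-trimethylcyclohex-2-en-1-yl 4-nitrobenzoate F7; K2CO3 in MeOH returns to the route at 23.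

## Further compounds

F1 | step 3 | (4R)-4-benzyl-3-{[(1R)-4-(TBS-oxy)-3,5,5-trimethylcyclohex-3-en-1-yl]carbonyl}-1,3-oxazolidin-2-one | CC1=C(O[Si](C)(C)C(C)(C)C)C(C)(C)C[C@H](C(=O)N2C(=O)OC[C@H]2Cc3ccccc3)C1
F2 | step 3 | (1R)-4-(TBS-oxy)-N-methoxy-N,3,5,5-tetramethylcyclohex-3-ene-1-carboxamide | CC1=C(O[Si](C)(C)C(C)(C)C)C(C)(C)C[C@H](C(=O)N(C)OC)C1
F3 | step 4 | (4R)-4-acetyl-2,2,6-trimethylcyclohexan-1-one (both C6 epimers) | CC1C(=O)C(C)(C)C[C@H](C(C)=O)C1
F4 | step 4 | (4R)-2,2,6-trimethyl-4-(2-methyl-1,3-dioxolan-2-yl)cyclohexan-1-one (both C6 epimers) | CC1C(=O)C(C)(C)C[C@H](C2(C)OCCO2)C1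
F5 | step 4 | (4R)-2,6,6-trimethyl-4-(2-methyl-1,3-dioxolan-2-yl)cyclohex-1-en-1-yl nonafluorobutane-1-sulfonate | CC1=C(OS(=O)(=O)C(F)(F)C(F)(F)C(F)(F)C(F)(F)F)C(C)(C)C[C@H](C2(C)OCCO2)C1
F6 | step 16 | (1S,6S)-6-(TBS-oxy)-3-[(3E)-5-(TBS-oxy)-3-methylpent-3-en-1-yn-1-yl]-2,4,4-trimethylcyclohex-2-en-1-ol | CC1=C(C#C/C(C)=C/CO[Si](C)(C)C(C)(C)C)C(C)(C)C[C@H](O[Si](C)(C)C(C)(C)C)[C@H]1O
F7 | step 16 | (1R,6S)-6-(TBS-oxy)-3-[(3E)-5-(TBS-oxy)-3-methylpent-3-en-1-yn-1-yl]-2,4,4-trimethylcyclohex-2-en-1-yl 4-nitrobenzoate | CC1=C(C#C/C(C)=C/CO[Si](C)(C)C(C)(C)C)C(C)(C)C[C@H](O[Si](C)(C)C(C)(C)C)[C@@H]1OC(=O)c2ccc(cc2)[N+](=O)[O-]
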